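All runs come from a simulation on assumed constants.

Follow the reagent through this flask entry by entry, for at 0.950 equiv it is the limiting reagent, and plot the target against the logarithm of the clock.

| flask | starting material | reagent | free catalyst | remark |
|---|---|---|---|---|
| winter | 1.1 M | 0.95 equiv | 0.089 mol% | run made earlier |
| summer | 2.2 M | 0.95 equiv | 0.044 mol% | run made earlier |
| flask | 2.2 M | 0.950 equiv | 0.089 mol% |  |

| run | time / min | target / % |
|---|---|---|
| winter | 0.833 | 4.3 |
| winter | 2.50 | 8.9 |
| winter | 4.00 | 11.8 |
| winter | 6.00 | 13.6 |
| winter | 10.0 | 17.7 |
| winter | 12.0 | 18.7 |
| summer | 1.00 | 3.1 |
| summer | 3.00 | 10.4 |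
| summer | 6.00 | 12.1 |
| summer | 8.00 | 16.1 |
| summer | 12.0 | 20.0 |

(each reading ± 1 percentage point)

- factor on the rate of making target when 30 % of the starting material are converted if reagent is charged twice over
- factor on the rate when 30 % of the starting material are converted if free catalyst is charged at 0.02 mol% instead

- on the list of suspects stand: reagent + free catalyst <-> catalyst intermediate A; starting material + catalyst intermediate A <-> catalyst intermediate B; catalyst intermediate B <-> catalyst intermediate C; catalyst intermediate C -> free catalyst + target; 2 catalyst intermediate A -> spent catalyst

I open the ledger with the reagent charged to this flask. The first entry is the catalyst, each form of which holds one reagent at most: 0.089 mol% of the starting material, against a charge of 0.950 equiv. The second entry is the target, taken mole for mole, and at 30 % conversion it holds 31.6 % of the charge, so the books close with 68.4 % of the charge outside the target, the first entry included.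

The summer run slows with 78.9 % of its reagent outside the target at its last reading. There the target climbs from 10.4 % at 3.00 min to 20.0 % at 12.0 min, or 16 percentage points per tenfold of time. This reading is the decade gain, the conversion that costs a tenfold in rate on such a line.

The suspected death takes two catalyst intermediate A, so if catalyst intermediate A keeps a fixed share of the working catalyst, the working catalyst lost per point of target is proportional to the working catalyst present. I therefore expect the logarithm of the rate to fall with conversion along the same slope for either loading, with the charges of starting material and reagent held as in this flask. The smaller charge then shifts that line by −0.648, a factor of 0.225, worth 10 points of conversion. Both runs hold reagent at the same equivalents, so I get no figure for doubling it.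

The forecast gives 0.9 for doubled reagent and 0.225 for the smaller charge, holding that “Rate at fixed conversion is thus proportional to loading”.

The flask gives 0.957 for doubled reagent and 0.225 for the smaller charge, with 93.9 % of the catalyst as spent catalyst at 30 % conversion.

    reagent + free catalyst ⇌ catalyst intermediate A (K = 5.70 L mol⁻¹, k = 61.0 L mol⁻¹ s⁻¹)
    starting material + catalyst intermediate A ⇌ catalyst intermediate B (K = 0.840 L mol⁻¹, k = 40.0 L mol⁻¹ s⁻¹)
    catalyst intermediate B ⇌ catalyst intermediate C (K = 0.620, k = 2.50 s⁻¹)
    catalyst intermediate C → free catalyst + target (k = 140 s⁻¹)
    2 catalyst intermediate A → spent catalyst (k = 20.0 L mol⁻¹ s⁻¹)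

Adding the decade gain of 16 points to the 29.6 % of target in this flask at 20.0 min reads 45.6 % for 200 min; the flask stands at 46.5 %, with catalyst intermediate A down ten times, from 2.66 % to 0.250 %.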